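The target is cut at the central bond of the E,E-diene into two dihydropyrano-tropolone halves, and the whole plan rests on ring B: its ring oxygen O1, the oxygen-bearing C2 and the methyl-bearing C3 are the oxygen and the two carbons of a trans-2,3-epoxy alcohol that hangs by one CH2 group on a 6-methoxytropone. In one operation trimethylaluminium puts the methyl group on C3 with inversion, and the C2 alkoxide set free adds to tropone C6 and expels methoxide, which closes ring B 2,3-trans. The precursor is the (2S,3S)-epoxy alcohol made by Sharpless epoxidation of an E-allylic alcohol carried by the dimethoxytropone.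

Key step: step 10

Remark: the tropolone rings of the target are drawn as one of two rapidly interconverting tautomers; the hydroxy-oxo arrangement formed in step 19 is the same compound.
Remark: the alkoxy leaving group on the tropone is methoxy, the same group that protects the tropolone oxygen, so that alkoxide released in the ring closures can only exchange degenerately.
Remark: monocyclic troponoids are numbered C1 (C=O), C2 (OMe), C3 (H), C4 (Me), C5 (carbon substituent), C6 (OMe), C7 (H); the bicyclic halves are named as cyclohepta[b]pyrans (O1, C2, C3, C4, C4a, C5 to C9, C9a).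
Remark: (R)-but-3-ene-1,2-diol and (E)-3-(tributylstannyl)prop-2-en-1-ol are taken as purchasable.

Step 1
Reactants: 1 2-methylanisole
Product: 2 1-methoxy-2-methylcyclohexa-1,4-diene
Conditions: Li, NH3 (l), THF, t-BuOH, −78 °C to −33 °C; then NH4Cl
Reagents that add atoms: none
Why: Birch reduction leaves the two donor-substituted carbons on one double bond, so the 1,4-diene carries a tetrasubstituted enol ether and an isolated cis-alkene; no stereocentre is formed.

Step 2
Reactants: 2 1-methoxy-2-methylcyclohexa-1,4-diene
Product: 3 rac-7,7-dibromo-1-methoxy-6-methylbicyclo[4.1.0]hept-3-ene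
Conditions: CHBr3, KOtBu, pentane, −20 °C to 0 °C
Reagents that add atoms: bromoform, BrC(Br)Br
Why: Dihalocarbene cyclopropanation, in which electrophilic dibromocarbene adds to the electron-rich enol ether double bond in preference to the isolated alkene; the cis ring fusion is the only one possible and the racemic stereocentres are erased in step 4.

Step 3
Reactants: 3 rac-7,7-dibromo-1-methoxy-6-methylbicyclo[4.1.0]hept-3-ene
Product: 4 rac-7,7-dibromo-1-methoxy-6-methylbicyclo[4.1.0]heptane-3,4-diol
Conditions: OsO4 (2 mol%), NMO, acetone–H2O, 0 °C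
Reagents that add atoms: N-methylmorpholine N-oxide, C[N+]1([O-])CCOCC1; water, O
Why: Catalytic OsO4/NMO syn-dihydroxylation of the remaining cis-alkene from the face opposite the CBr2 bridge, run cold to keep the donor-substituted dibromocyclopropane closed; the diol stereocentres are erased in step 4.

Step 4
Reactants: 4 rac-7,7-dibromo-1-methoxy-6-methylbicyclo[4.1.0]heptane-3,4-diol
Product: 6 5-bromo-2-hydroxy-6-methoxy-4-methylcyclohepta-2,4,6-trien-1-one, via 1,2-diketone 5 (not isolated)
Conditions: TFAA, DMSO, CH2Cl2, −60 °C; then Et3N, −60 °C to 23 °C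
Reagents that add atoms: none
Why: Swern-type double oxidation gives the 1,2-diketone, whose amine-promoted enolisation sets off the known ring expansion of ring-fused gem-dibromocyclopropanes (disrotatory C–C opening with loss of bromide, pushed by the methoxy group, then loss of a proton) to the aromatic bromotropolone with bromine on the former carbene carbon between C–Me and C–OMe.

Step 5
Reactants: 6 5-bromo-2-hydroxy-6-methoxy-4-methylcyclohepta-2,4,6-trien-1-one
Product: 7 5-bromo-2,6-dimethoxy-4-methylcyclohepta-2,4,6-trien-1-one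
Conditions: MeI, K2CO3, acetone, 23 °C; chromatography
Reagents that add atoms: iodomethane, CI
Why: Williamson O-methylation of the ambident tropolonate is not expected to discriminate strongly between the two oxygens, so 7 is separated by chromatography from the ether methylated on the other tropolone oxygen.

Step 6
Reactants: 7 5-bromo-2,6-dimethoxy-4-methylcyclohepta-2,4,6-trien-1-one
Product: 8 5-(hydroxymethyl)-2,6-dimethoxy-4-methylcyclohepta-2,4,6-trien-1-one
Conditions: Bu3SnCH2OH, Pd(PPh3)4 (5 mol%), 1,4-dioxane, 90 °C
Reagents that add atoms: (tributylstannyl)methanol, CCCC[Sn](CCCC)(CCCC)CO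
Why: Stille coupling, in which zerovalent palladium inserts into the activated C5–Br bond of the bromotropone and the stannane transfers its hydroxymethyl group to the position between C4–Me and C6–OMe.

Step 7
Reactants: 8 5-(hydroxymethyl)-2,6-dimethoxy-4-methylcyclohepta-2,4,6-trien-1-one
Product: 9 5-(bromomethyl)-2,6-dimethoxy-4-methylcyclohepta-2,4,6-trien-1-one
Conditions: CBr4, PPh3, CH2Cl2, 0 °C
Reagents that add atoms: tetrabromomethane, BrC(Br)(Br)Br
Why: Appel bromination converts the primary benzylic-type alcohol into the bromide under neutral conditions that leave both vinylogous ester ethers untouched.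

Step 8
Reactants: 9 5-(bromomethyl)-2,6-dimethoxy-4-methylcyclohepta-2,4,6-trien-1-one; 10 (E)-3-(tributylstannyl)prop-2-en-1-ol
Product: 11 5-[(2E)-4-hydroxybut-2-en-1-yl]-2,6-dimethoxy-4-methylcyclohepta-2,4,6-trien-1-one
Conditions: Pd2(dba)3 (2.5 mol%), P(2-furyl)3, THF, 50 °C
Reagents that add atoms: none
Why: Stille coupling of a benzylic-type bromide with an alkenylstannane, which transfers the alkenyl group with retention of its E geometry and tolerates the free hydroxyl.

Step 9
Reactants: 11 5-[(2E)-4-hydroxybut-2-en-1-yl]-2,6-dimethoxy-4-methylcyclohepta-2,4,6-trien-1-one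
Product: 12 5-{[(2S,3S)-3-(hydroxymethyl)oxiran-2-yl]methyl}-2,6-dimethoxy-4-methylcyclohepta-2,4,6-trien-1-one
Conditions: Ti(OiPr)4 (full equivalent), L-(+)-diethyl tartrate, t-BuOOH, 4 Å MS, CH2Cl2, −20 °C
Reagents that add atoms: tert-butyl hydroperoxide, CC(C)(C)OO
Why: Sharpless asymmetric epoxidation, in which the titanium–L-(+)-tartrate complex delivers the peroxide oxygen to one face of the E-allylic alcohol and so sets both epoxide stereocentres as (2S,3S) (reagent control, trans from the E-alkene), while the electron-poor tropone double bonds are inert to the electrophilic oxidant.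

Step 10
Reactants: 12 5-{[(2S,3S)-3-(hydroxymethyl)oxiran-2-yl]methyl}-2,6-dimethoxy-4-methylcyclohepta-2,4,6-trien-1-one
Product: 14 (2R,3R)-2-(hydroxymethyl)-7-methoxy-3,5-dimethyl-3,4-dihydrocyclohepta[b]pyran-8(2H)-one, via 1,2-diol 13 (not isolated)
Conditions: Me3Al (4 equiv), CH2Cl2–hexane, −30 °C to 0 °C; then MeOH, NaOMe, THF, 23 °C; aq. KNaC4H4O6
Reagents that add atoms: trimethylaluminium, C[Al](C)C
Why: Me3Al first deprotonates the primary hydroxyl (methane), and the aluminium alkoxide so formed holds a second Me3Al on the epoxide oxygen, so that methyl is transferred to C3, the epoxide carbon remote from the carbinol, anti to the breaking C3–O bond; after the methanol quench, methoxide lets the secondary C2 alkoxide of diol 13 add to tropone C6 and expel methoxide (addition–elimination on a vinylogous ester). The closest known reaction types are the organoaluminium C3-opening of 2,3-epoxy alcohols to 1,2-diols and the alkoxide exchange of alkoxytropones, here run one after the other in one flask. Ring B is closed by a 6-exo-trig attack of oxygen on C6 (the C6=C7 bond lies outside the new ring); the primary alkoxide would have to form a seven-membered ring, spiro-addition at C5 has no leaving group and reverts, and exchange of the methoxy group on tropone C2 by methoxide is degenerate. The one new stereocentre, C3, is set by inversion at the epoxide carbon whose configuration came from the Sharpless epoxidation, while the C2–O bond is never broken, so the trans epoxide becomes the 2,3-trans (2R,3R) ring. The step needs C3- over C2-opening, which the aluminium-bound primary alkoxide secures by intramolecular delivery, and it needs the tropone to survive Me3Al, for which the reagent is kept to the smallest workable excess at low temperature while the tropone carbonyl is tied up as its Lewis acid complex.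

Step 11
Reactants: 14 (2R,3R)-2-(hydroxymethyl)-7-methoxy-3,5-dimethyl-3,4-dihydrocyclohepta[b]pyran-8(2H)-one
Product: 15 (2R,3R)-7-methoxy-3,5-dimethyl-8-oxo-2,3,4,8-tetrahydrocyclohepta[b]pyran-2-carbaldehyde
Conditions: Dess–Martin periodinane, NaHCO3, CH2Cl2, 0 °C to 23 °C
Reagents that add atoms: none
Why: Dess–Martin oxidation of the primary alcohol under buffered, non-basic conditions; the aldehyde is used at once, and its α-stereocentre C2 is in any case the more stable 2,3-trans epimer.

Step 12
Reactants: 15 (2R,3R)-7-methoxy-3,5-dimethyl-8-oxo-2,3,4,8-tetrahydrocyclohepta[b]pyran-2-carbaldehyde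
Product: 16 (2R,3R)-2-[(E)-2-iodoethenyl]-7-methoxy-3,5-dimethyl-3,4-dihydrocyclohepta[b]pyran-8(2H)-one
Conditions: CrCl2, CHI3, THF–1,4-dioxane (1:6), 0 °C to 23 °C
Reagents that add atoms: iodoform, IC(I)I
Why: Takai olefination, in which the geminal dichromium species made from iodoform and divalent chromium adds to the aldehyde and eliminates to the E-iodoalkene under neutral conditions that neither reduce the tropone nor epimerise C2.

Step 13
Reactants: 17 (R)-but-3-ene-1,2-diol
Product: 18 (4R)-4-ethenyl-2,2-dimethyl-1,3-dioxolane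
Conditions: 2,2-dimethoxypropane, TsOH (cat.), CH2Cl2, 23 °C
Reagents that add atoms: 2,2-dimethoxypropane, COC(C)(C)OC
Why: Acid-catalysed acetal exchange forms the dioxolane without touching any bond to the stereocentre.

Step 14
Reactants: 18 (4R)-4-ethenyl-2,2-dimethyl-1,3-dioxolane; 7 5-bromo-2,6-dimethoxy-4-methylcyclohepta-2,4,6-trien-1-one
Product: 20 5-{2-[(4R)-2,2-dimethyl-1,3-dioxolan-4-yl]ethyl}-2,6-dimethoxy-4-methylcyclohepta-2,4,6-trien-1-one, via B-alkyl-9-BBN borane 19 (not isolated)
Conditions: 9-BBN, THF, 0 °C to 23 °C; then 7, Pd(OAc)2, SPhos, K3PO4, THF–H2O, 50 °C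
Reagents that add atoms: none
Why: Anti-Markovnikov hydroboration of the terminal alkene followed by B-alkyl Suzuki–Miyaura coupling with the bromotropone builds the C5–CH2CH2 tether in one flask; the stereocentre, two bonds away from boron, is carried through unchanged.

Step 15
Reactants: 20 5-{2-[(4R)-2,2-dimethyl-1,3-dioxolan-4-yl]ethyl}-2,6-dimethoxy-4-methylcyclohepta-2,4,6-trien-1-one
Product: 22 (2R)-2-(hydroxymethyl)-7-methoxy-5-methyl-3,4-dihydrocyclohepta[b]pyran-8(2H)-one, via 1,2-diol 21 (not isolated)
Conditions: CSA, MeOH, 23 °C; evaporate; then NaOMe (0.3 equiv), THF, 23 °C to 40 °C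
Reagents that add atoms: none
Why: Acetal methanolysis followed by methoxide-catalysed intramolecular addition–elimination at tropone C6 (vinylogous transesterification, 6-exo for the secondary alkoxide, seven-membered for the primary one) closes ring D with retention at the stereocentre because its C–O bond is not broken, and methoxide exchange at the other methoxy group is degenerate.

Step 16
Reactants: 22 (2R)-2-(hydroxymethyl)-7-methoxy-5-methyl-3,4-dihydrocyclohepta[b]pyran-8(2H)-one
Product: 23 (2R)-7-methoxy-5-methyl-8-oxo-2,3,4,8-tetrahydrocyclohepta[b]pyran-2-carbaldehyde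
Conditions: Dess–Martin periodinane, NaHCO3, CH2Cl2, 0 °C to 23 °C
Reagents that add atoms: none
Why: Dess–Martin oxidation under buffered conditions; the aldehyde, whose only stereocentre is α to the carbonyl group, is not stored but taken straight into step 17.

Step 17
Reactants: 23 (2R)-7-methoxy-5-methyl-8-oxo-2,3,4,8-tetrahydrocyclohepta[b]pyran-2-carbaldehyde
Product: 24 (2R)-7-methoxy-5-methyl-2-[(E)-2-(4,4,5,5-tetramethyl-1,3,2-dioxaborolan-2-yl)ethenyl]-3,4-dihydrocyclohepta[b]pyran-8(2H)-one
Conditions: CrCl2, Cl2CHBpin, LiI, THF, 23 °C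
Reagents that add atoms: 2-(dichloromethyl)-4,4,5,5-tetramethyl-1,3,2-dioxaborolane, CC1(C)OB(C(Cl)Cl)OC1(C)C
Why: Takai-type olefination with the boryl-substituted geminal dichromium reagent gives the E-alkenyl pinacol boronate under neutral conditions, which protects the enolisable α-stereocentre.

Step 18
Reactants: 16 (2R,3R)-2-[(E)-2-iodoethenyl]-7-methoxy-3,5-dimethyl-3,4-dihydrocyclohepta[b]pyran-8(2H)-one; 24 (2R)-7-methoxy-5-methyl-2-[(E)-2-(4,4,5,5-tetramethyl-1,3,2-dioxaborolan-2-yl)ethenyl]-3,4-dihydrocyclohepta[b]pyran-8(2H)-one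
Product: 25 bis(O-methyl) ether of the target
Conditions: Pd(dppf)Cl2 (5 mol%), K3PO4, THF–H2O, 23 °C
Reagents that add atoms: none
Why: Suzuki–Miyaura coupling of the alkenyl iodide with the alkenyl boronate proceeds with retention at both double bonds and so forms the central bond of the E,E-diene; mild phosphate base at room temperature leaves the methoxytropones intact.

Step 19
Reactants: 25 bis(O-methyl) ether of the target
Product: 26 CNP0332980.1
Conditions: LiOH, THF–H2O, 40 °C; then aq. NH4Cl
Reagents that add atoms: lithium hydroxide, [Li+].[OH-]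
Why: Alkaline hydrolysis of the two 2-methoxytropone units, which behave as vinylogous methyl esters: hydroxide adds to the methoxy-bearing carbon next to the carbonyl group, the most electrophilic ring position, and expels methoxide, after which each tropolonate is shielded from further attack by its charge, and the allylic ring ethers and the stereocentres are stable to base.

Compound list
1 | 2-methylanisole | COc1ccccc1C | starting material
2 | 1-methoxy-2-methylcyclohexa-1,4-diene | COC1=C(C)CC=CC1 | intermediate
3 | rac-7,7-dibromo-1-methoxy-6-methylbicyclo[4.1.0]hept-3-ene (cis-fused, racemic) | COC12CC=CCC1(C)C2(Br)Br | intermediate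
4 | rac-7,7-dibromo-1-methoxy-6-methylbicyclo[4.1.0]heptane-3,4-diol (cis-diol anti to the CBr2 bridge, racemic) | COC12CC(O)C(O)CC1(C)C2(Br)Br | intermediate
5 | 7,7-dibromo-1-methoxy-6-methylbicyclo[4.1.0]heptane-3,4-dione (racemic) | COC12CC(=O)C(=O)CC1(C)C2(Br)Br | intermediate (not isolated)
6 | 5-bromo-2-hydroxy-6-methoxy-4-methylcyclohepta-2,4,6-trien-1-one (tropolone, one tautomer drawn) | COc1cc(=O)c(O)cc(C)c1Br | intermediate
7 | 5-bromo-2,6-dimethoxy-4-methylcyclohepta-2,4,6-trien-1-one | COc1cc(=O)c(OC)cc(C)c1Br | intermediate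
8 | 5-(hydroxymethyl)-2,6-dimethoxy-4-methylcyclohepta-2,4,6-trien-1-one | COc1cc(=O)c(OC)cc(C)c1CO | intermediate
9 | 5-(bromomethyl)-2,6-dimethoxy-4-methylcyclohepta-2,4,6-trien-1-one | COc1cc(=O)c(OC)cc(C)c1CBr | intermediate
10 | (E)-3-(tributylstannyl)prop-2-en-1-ol | CCCC[Sn](CCCC)(CCCC)/C=C/CO | starting material
11 | 5-[(2E)-4-hydroxybut-2-en-1-yl]-2,6-dimethoxy-4-methylcyclohepta-2,4,6-trien-1-one | COc1cc(=O)c(OC)cc(C)c1C/C=C/CO | intermediate
12 | 5-{[(2S,3S)-3-(hydroxymethyl)oxiran-2-yl]methyl}-2,6-dimethoxy-4-methylcyclohepta-2,4,6-trien-1-one (trans epoxy alcohol, precursor of the key step) | OC[C@@H]1O[C@H]1Cc1c(C)cc(OC)c(=O)cc1OC | intermediate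
13 | 5-[(2R,3R)-3,4-dihydroxy-2-methylbutyl]-2,6-dimethoxy-4-methylcyclohepta-2,4,6-trien-1-one (formed as its aluminium alkoxide) | Cc1cc(OC)c(=O)cc(OC)c1C[C@@H](C)[C@@H](O)CO | intermediate (not isolated)
14 | (2R,3R)-2-(hydroxymethyl)-7-methoxy-3,5-dimethyl-3,4-dihydrocyclohepta[b]pyran-8(2H)-one (ring A and B half, product of the key step) | Cc1cc(OC)c(=O)cc2c1C[C@@H](C)[C@H](CO)O2 | intermediate
15 | (2R,3R)-7-methoxy-3,5-dimethyl-8-oxo-2,3,4,8-tetrahydrocyclohepta[b]pyran-2-carbaldehyde | Cc1cc(OC)c(=O)cc2c1C[C@@H](C)[C@H](C=O)O2 | intermediate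
16 | (2R,3R)-2-[(E)-2-iodoethenyl]-7-methoxy-3,5-dimethyl-3,4-dihydrocyclohepta[b]pyran-8(2H)-one | Cc1cc(OC)c(=O)cc2c1C[C@@H](C)[C@H](/C=C/I)O2 | intermediate
17 | (R)-but-3-ene-1,2-diol | C=C[C@@H](O)CO | starting material
18 | (4R)-4-ethenyl-2,2-dimethyl-1,3-dioxolane | C=C[C@@H]1COC(C)(C)O1 | intermediate
19 | 9-{2-[(4R)-2,2-dimethyl-1,3-dioxolan-4-yl]ethyl}-9-borabicyclo[3.3.1]nonane | B1(CC[C@@H]2COC(C)(C)O2)C3CCCC1CCC3 | intermediate (not isolated)
20 | 5-{2-[(4R)-2,2-dimethyl-1,3-dioxolan-4-yl]ethyl}-2,6-dimethoxy-4-methylcyclohepta-2,4,6-trien-1-one | COc1cc(=O)c(OC)cc(C)c1CC[C@@H]1COC(C)(C)O1 | intermediate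
21 | 5-[(3R)-3,4-dihydroxybutyl]-2,6-dimethoxy-4-methylcyclohepta-2,4,6-trien-1-one | COc1cc(=O)c(OC)cc(C)c1CC[C@@H](O)CO | intermediate (not isolated)
22 | (2R)-2-(hydroxymethyl)-7-methoxy-5-methyl-3,4-dihydrocyclohepta[b]pyran-8(2H)-one (ring C and D half) | OC[C@H]1CCc2c(C)cc(OC)c(=O)cc2O1 | intermediate
23 | (2R)-7-methoxy-5-methyl-8-oxo-2,3,4,8-tetrahydrocyclohepta[b]pyran-2-carbaldehyde | O=C[C@H]1CCc2c(C)cc(OC)c(=O)cc2O1 | intermediate
24 | (2R)-7-methoxy-5-methyl-2-[(E)-2-(4,4,5,5-tetramethyl-1,3,2-dioxaborolan-2-yl)ethenyl]-3,4-dihydrocyclohepta[b]pyran-8(2H)-one | CC1(C)OB(/C=C/[C@H]2CCc3c(C)cc(OC)c(=O)cc3O2)OC1(C)C | intermediate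
25 | (2R,3R)-7-methoxy-2-{(1E,3E)-4-[(2R)-7-methoxy-5-methyl-8-oxo-2,3,4,8-tetrahydrocyclohepta[b]pyran-2-yl]buta-1,3-dien-1-yl}-3,5-dimethyl-3,4-dihydrocyclohepta[b]pyran-8(2H)-one | Cc1cc(OC)c(=O)cc2c1C[C@@H](C)[C@H](/C=C/C=C/[C@H]1CCc3c(C)cc(OC)c(=O)cc3O1)O2 | intermediate
26 | CNP0332980.1, the bis-tropolone with (2R,3R) ring B, (2R) ring D and an E,E-diene | Cc1cc(=O)c(O)cc2c1C[C@@H](C)[C@H](/C=C/C=C/[C@H]1CCc3c(C)cc(=O)c(O)cc3O1)O2 | target

Total step count: 19. Longest linear sequence: 14 steps (steps 1 to 12, then 18 and 19, from 2-methylanisole); the ring C and D branch (steps 13 to 17) joins at step 18.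

Steps most likely to fail

Step 10. Trimethylaluminium may transfer methyl to the Lewis-acid-activated tropone (carbonyl or ring carbon) instead of the epoxide. The chelating methoxytropone may also hold back the aluminium needed for directed delivery, so that C3/C2 regiocontrol erodes or the opening stalls. The fallback sets out from bromotropone 7 and returns at 14; it brings the C3 methyl group in with the side chain. Purchased methyl (S)-2,2-dimethyl-1,3-dioxolane-4-carboxylate and MeMgBr should give 2-[(4S)-2,2-dimethyl-1,3-dioxolan-4-yl]propan-2-ol F1, which Burgess reagent dehydrates towards a methyl group to (4R)-2,2-dimethyl-4-(prop-1-en-2-yl)-1,3-dioxolane F2. Hydroboration with 9-BBN, anti-selective by substrate control for a 1,1-disubstituted alkene next to an oxygen-bearing stereocentre, should set the methyl stereocentre and give 9-{(2R)-2-[(4R)-2,2-dimethyl-1,3-dioxolan-4-yl]propyl}-9-borabicyclo[3.3.1]nonane F3. B-alkyl Suzuki–Miyaura coupling with 7 (Pd(OAc)2, SPhos, K3PO4) gives 5-{(2R)-2-[(4R)-2,2-dimethyl-1,3-dioxolan-4-yl]propyl}-2,6-dimethoxy-4-methylcyclohepta-2,4,6-trien-1-one F4. Methanolysis (CSA, MeOH) frees diol 13, and NaOMe closes ring B to 14 as in the second stage of step 10.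

Step 5. The alkylation may fall mainly on the wrong tropolone oxygen, since the anion is ambident and the C6 methoxy group biases it only weakly. The fallback sets out from 6 and returns at 7; it runs the step as a separation and recycle loop. The unwanted ether 5-bromo-2,4-dimethoxy-6-methylcyclohepta-2,4,6-trien-1-one F5 is hydrolysed with dilute aqueous NaOH (addition–elimination at its methoxy-bearing α-carbon, then acidification) back to tropolone 6, which is methylated again, so that material is funnelled to 7 over the cycles.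

Step 19. Hydroxide may also add to the ring-fusion carbon C9a and open ring B or ring D, or the tropolone ether may undergo base-induced ring contraction before it is cleaved. The fallback sets out from 25 and returns at 26; it cleaves the O–CH3 bond instead of the ring C–O bond. LiI in pyridine at 80 °C should demethylate by nucleophilic attack of iodide on the methyl carbon, directed by chelation of lithium between the tropone carbonyl and the methoxy oxygen; mild acidification then gives 26. No further compound arises (F0).

Further compounds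
F1 | step 10 | 2-[(4S)-2,2-dimethyl-1,3-dioxolan-4-yl]propan-2-ol | CC(C)(O)[C@@H]1COC(C)(C)O1
F2 | step 10 | (4R)-2,2-dimethyl-4-(prop-1-en-2-yl)-1,3-dioxolane | CC(=C)[C@@H]1COC(C)(C)O1
F3 | step 10 | 9-{(2R)-2-[(4R)-2,2-dimethyl-1,3-dioxolan-4-yl]propyl}-9-borabicyclo[3.3.1]nonane | B1(C[C@@H](C)[C@@H]2COC(C)(C)O2)C3CCCC1CCC3
F4 | step 10 | 5-{(2R)-2-[(4R)-2,2-dimethyl-1,3-dioxolan-4-yl]propyl}-2,6-dimethoxy-4-methylcyclohepta-2,4,6-trien-1-one | Cc1cc(OC)c(=O)cc(OC)c1C[C@@H](C)[C@@H]1COC(C)(C)O1
F5 | step 5 | 5-bromo-2,4-dimethoxy-6-methylcyclohepta-2,4,6-trien-1-one | COc1cc(OC)c(=O)cc(C)c1Br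
F0 | step 19 | none | none
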